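## Retrosynthetic overview
1. The target comes from a perbenzylated (4β→6) dimer by Ag-assisted C4–S → C4–OH hydrolysis and then global hydrogenolysis. That dimer carries a 4β-arylthio group in the lower unit and a bromine cap at C6 of the upper unit.
2. The key disconnection is the interflavanyl bond C4(upper)–C6(lower). It is made late by BF3-promoted union of two flavan monomers of equal size: a 6-bromo-4-methoxyflavan-3-ol (electrophile) and a 4-arylthioflavan-3-ol (nucleophile).
3. Each monomer is opened in ring C at O1–C8a (intramolecular SNAr on an aryl fluoride, which leaves C2 untouched) and at C4–C4a (aryllithium plus aldehyde).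
4. Both monomers use one aldehyde that holds ring B, C2, C3 and C4. It is built from catechol, DMF and allyl alcohol, and a Brown syn-alkoxyallylboration sets C2 and C3. Ring A comes from 2-fluorophenol (lower) or 1-bromo-4-fluorobenzene (upper) by formylation/Dakin oxygenation.
5. Ring order: the two C rings are closed separately, then the units are joined. Upper C4 is set in the union and lower C4 in the hydrolysis.

Assumption: the carbinol carbon made in steps 16 and 19 (later C-4) is an epimer mixture that is carried on unseparated. Its SMILES centre is left open until steps 18 and 21 reset it through the C-4 cation.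

## Route

**Aldehyde fragment (ring B + C2–C3–C4)**

Step 1
Reactants: 1 catechol
Product: 2 1,2-bis(benzyloxy)benzene
Conditions: BnBr (2.3 equiv), K2CO3, DMF, 60 °C, N2
Reagents that add atoms: benzyl bromide, BrCc1ccccc1
Why: Williamson ether synthesis; both phenoxides are alkylated, giving ethers that survive the later bases, organolithiums and Lewis acids and fall off by hydrogenolysis at the end.

Step 2
Reactants: 2 1,2-bis(benzyloxy)benzene
Product: 3 1,2-bis(benzyloxy)-4-bromobenzene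
Conditions: NBS (1.0 equiv), MeCN, 0 °C → rt
Reagents that add atoms: N-bromosuccinimide, O=C1CCC(=O)N1Br
Why: Electrophilic aromatic bromination; NBS in MeCN attacks para to one benzyloxy group, and the first bromine deactivates the ring against a second attack.

Step 3
Reactants: 3 1,2-bis(benzyloxy)-4-bromobenzene
Product: 5 3,4-bis(benzyloxy)benzaldehyde, via 3,4-bis(benzyloxy)phenyllithium 4 (not isolated)
Conditions: n-BuLi, THF, −78 °C; DMF, −78 °C → 0 °C; then H2O
Reagents that add atoms: N,N-dimethylformamide, CN(C)C=O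
Why: Bromine–lithium exchange followed by Bouveault formylation; exchange at −78 °C is far faster than benzylic deprotonation of the ethers.

Step 4
Reactants: 6 allyl alcohol
Product: 7 3-(methoxymethoxy)prop-1-ene
Conditions: MOMCl, (i-Pr)2NEt, CH2Cl2, 0 °C → rt; distil
Reagents that add atoms: chloromethyl methyl ether, COCCl
Why: O-alkylation to the MOM acetal, whose oxygen later chelates lithium and locks the allyl anion in the Z geometry.

Step 5
Reactants: 7 3-(methoxymethoxy)prop-1-ene; 5 3,4-bis(benzyloxy)benzaldehyde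
Product: 11 (1R,2R)-1-[3,4-bis(benzyloxy)phenyl]-2-(methoxymethoxy)but-3-en-1-ol, via (Z)-3-(methoxymethoxy)allyllithium 8 (not isolated), via (Z)-MOMO-allyl-bis(isopinocampheyl)borane 9 (not isolated), via bis(isopinocampheyl)borinate of the adduct 10 (not isolated)
Conditions: s-BuLi, THF, −78 °C; (−)-Ipc2BOMe; BF3·OEt2; then 5, −78 °C → rt; NaOH, H2O2
Reagents that add atoms: none
Why: Brown asymmetric γ-alkoxyallylboration; the Z-allylborane reacts through a closed Zimmerman–Traxler chair to give the syn product, and the Ipc groups derived from (+)-α-pinene direct attack to the Si face of 5, which sets (1R,2R), the future C-2 and C-3 of both flavan units.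

Step 6
Reactants: 11 (1R,2R)-1-[3,4-bis(benzyloxy)phenyl]-2-(methoxymethoxy)but-3-en-1-ol
Product: 12 (1R,2R)-1-[3,4-bis(benzyloxy)phenyl]-1-(tert-butyldimethylsilyloxy)-2-(methoxymethoxy)but-3-ene
Conditions: t-BuMe2SiCl, imidazole, DMF, 40 °C
Reagents that add atoms: tert-butyldimethylsilyl chloride, CC(C)(C)[Si](C)(C)Cl
Why: Imidazole-promoted silylation masks the benzylic hydroxyl, so the coming β-oxy aldehyde can neither dehydrate nor undergo retro-aldol cleavage; no stereocentre is touched.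

Step 7
Reactants: 12 (1R,2R)-1-[3,4-bis(benzyloxy)phenyl]-1-(tert-butyldimethylsilyloxy)-2-(methoxymethoxy)but-3-ene
Product: 14 (2S,3R)-3-[3,4-bis(benzyloxy)phenyl]-3-(tert-butyldimethylsilyloxy)-2-(methoxymethoxy)propanal, via terminal 1,2-diol 13 (not isolated)
Conditions: OsO4 (2 mol %), NaIO4 (4 equiv), 2,6-lutidine, dioxane–H2O 3:1, rt
Reagents that add atoms: OsO4, O=[Os](=O)(=O)=O; NaIO4, [Na+].[O-]I(=O)(=O)=O (together they supply the aldehyde oxygen)
Why: Lemieux–Johnson cleavage in lutidine buffer removes only the terminal CH2, leaves the electron-rich rings alone (which ozone might attack), and does not epimerise the α-alkoxy aldehyde; the descriptor change at C-2 reflects priorities only.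

**Ring A of the lower unit**

Step 8
Reactants: 15 2-fluorophenol
Product: 16 3-fluoro-2-hydroxybenzaldehyde
Conditions: MgCl2, Et3N, (CH2O)n, MeCN, reflux; aq HCl
Reagents that add atoms: paraformaldehyde (as formaldehyde), C=O
Why: Casnati–Skattebøl ortho-formylation; the magnesium phenoxide delivers formaldehyde only to the free ortho position, and a second formaldehyde takes up the hydride.

Step 9
Reactants: 16 3-fluoro-2-hydroxybenzaldehyde
Product: 18 3-fluorobenzene-1,2-diol, via 3-fluoro-2-hydroxyphenyl formate 17 (not isolated)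
Conditions: 30% H2O2, NaOH, H2O, 0 °C → rt, N2; aq HCl
Reagents that add atoms: hydrogen peroxide, OO
Why: Dakin oxidation; the ortho-hydroxyaryl group migrates to oxygen and the formate is saponified in the flask.

Step 10
Reactants: 18 3-fluorobenzene-1,2-diol
Product: 19 1,2-bis(benzyloxy)-3-fluorobenzene
Conditions: BnBr (2.3 equiv), K2CO3, DMF, 60 °C, N2
Reagents that add atoms: benzyl bromide, BrCc1ccccc1
Why: Williamson ether synthesis, as in step 1.

Step 11
Reactants: 19 1,2-bis(benzyloxy)-3-fluorobenzene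
Product: 20 1,2-bis(benzyloxy)-4-bromo-3-fluorobenzene
Conditions: NBS (1.0 equiv), MeCN, 0 °C → rt
Reagents that add atoms: N-bromosuccinimide, O=C1CCC(=O)N1Br
Why: Electrophilic aromatic bromination; the unhindered 1-benzyloxy group directs para while the flanked 2-benzyloxy group is twisted out of conjugation, so bromine enters next to fluorine, as it does with 3-fluoroanisole.

**Ring A of the upper unit (carries the C-6 cap)**

Step 12
Reactants: 21 1-bromo-4-fluorobenzene
Product: 24 5-bromo-2-fluorophenol, via 5-bromo-2-fluorophenyllithium 22 (not isolated), via dimethyl 5-bromo-2-fluorophenylboronate 23 (not isolated)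
Conditions: LiN(i-Pr)2, THF, −78 °C; B(OMe)3, → rt; AcOH, 30% H2O2, 0 °C → rt
Reagents that add atoms: hydrogen peroxide, OO
Why: Directed ortho-lithiation at the most acidic C–H next to fluorine, followed by borylation and oxidative boron-to-oxygen migration; the amide base does not exchange the bromine.

Step 13
Reactants: 24 5-bromo-2-fluorophenol
Product: 25 6-bromo-3-fluoro-2-hydroxybenzaldehyde
Conditions: MgCl2, Et3N, (CH2O)n, MeCN, reflux; aq HCl
Reagents that add atoms: paraformaldehyde (as formaldehyde), C=O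
Why: Casnati–Skattebøl ortho-formylation; only one ortho position is free, so the regiochemistry is fixed, as in the formylation of 2,5-dihalophenols.

Step 14
Reactants: 25 6-bromo-3-fluoro-2-hydroxybenzaldehyde
Product: 27 3-bromo-6-fluorobenzene-1,2-diol, via 6-bromo-3-fluoro-2-hydroxyphenyl formate 26 (not isolated)
Conditions: 30% H2O2, NaOH, H2O, 0 °C → rt, N2; aq HCl
Reagents that add atoms: hydrogen peroxide, OO
Why: Dakin oxidation, as in step 9; the halogens are inert to alkaline peroxide.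

Step 15
Reactants: 27 3-bromo-6-fluorobenzene-1,2-diol
Product: 28 2,3-bis(benzyloxy)-1-bromo-4-fluorobenzene
Conditions: BnBr (2.4 equiv), K2CO3, DMF, 70 °C, N2
Reagents that add atoms: benzyl bromide, BrCc1ccccc1
Why: Williamson ether synthesis; fluorine and bromine now sit para to each other, which is exactly the C-8a/C-6 relation of the upper flavan.

**Lower monomer**

Step 16
Reactants: 20 1,2-bis(benzyloxy)-4-bromo-3-fluorobenzene; 14 (2S,3R)-3-[3,4-bis(benzyloxy)phenyl]-3-(tert-butyldimethylsilyloxy)-2-(methoxymethoxy)propanal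
Product: 31 (2S,3R)-1-[3,4-bis(benzyloxy)-2-fluorophenyl]-3-[3,4-bis(benzyloxy)phenyl]-2-(methoxymethoxy)propane-1,3-diol, via 3,4-bis(benzyloxy)-2-fluorophenyllithium 29 (not isolated), via silyl ether adduct 30 (not isolated)
Conditions: 20, n-BuLi, THF, −78 °C; 14, −78 °C; AcOH; Bu4NF, 0 °C → rt
Reagents that add atoms: none
Why: Bromine–lithium exchange and 1,2-addition of the 2-fluoroaryllithium (stable at −78 °C) form the C4–C4a bond without touching C-2 or C-3, and fluoride desilylation in the same flask makes any silyl migration harmless.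

Step 17
Reactants: 31 (2S,3R)-1-[3,4-bis(benzyloxy)-2-fluorophenyl]-3-[3,4-bis(benzyloxy)phenyl]-2-(methoxymethoxy)propane-1,3-diol
Product: 32 (2R,3R)-7,8-bis(benzyloxy)-2-[3,4-bis(benzyloxy)phenyl]-3-(methoxymethoxy)chroman-4-ol
Conditions: KN(SiMe3)2 (1.3 equiv), 18-crown-6, THF, 0 → 60 °C
Reagents that add atoms: none
Why: Intramolecular SNAr closes ring C; only the ring-B benzylic alkoxide reaches the C–F carbon through a six-membered transition state, and because its C–O bond is never broken the syn relationship from step 5 becomes the 2,3-cis (2R,3R) flavan.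

Step 18
Reactants: 32 (2R,3R)-7,8-bis(benzyloxy)-2-[3,4-bis(benzyloxy)phenyl]-3-(methoxymethoxy)chroman-4-ol
Product: 33 (2R,3S,4S)-7,8-bis(benzyloxy)-2-[3,4-bis(benzyloxy)phenyl]-4-[(2,6-dimethylphenyl)sulfanyl]chroman-3-ol
Conditions: 2,6-dimethylbenzenethiol (5 equiv), HCl (1.25 M in MeOH)–CH2Cl2 1:1, 40 °C
Reagents that add atoms: 2,6-dimethylbenzenethiol, Cc1cccc(C)c1S
Why: Acid thiolysis (SN1) with concurrent MOM methanolysis; both C-4 epimers give one cation, which the thiol captures faster than any arene and only from the β face anti to the axial 3-oxygen (3,4-trans); the change of the C-3 label to S is a priority effect only.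

**Upper monomer**

Step 19
Reactants: 28 2,3-bis(benzyloxy)-1-bromo-4-fluorobenzene; 14 (2S,3R)-3-[3,4-bis(benzyloxy)phenyl]-3-(tert-butyldimethylsilyloxy)-2-(methoxymethoxy)propanal
Product: 36 (2S,3R)-1-[3,4-bis(benzyloxy)-5-bromo-2-fluorophenyl]-3-[3,4-bis(benzyloxy)phenyl]-2-(methoxymethoxy)propane-1,3-diol, via 3,4-bis(benzyloxy)-5-bromo-2-fluorophenyllithium 34 (not isolated), via silyl ether adduct 35 (not isolated)
Conditions: 28, LiN(i-Pr)2, THF, −78 °C; 14, −78 °C; AcOH; Bu4NF, 0 °C → rt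
Reagents that add atoms: none
Why: Deprotonative ortho-lithiation next to fluorine (the same site selectivity as in step 12, with the bromine kept) followed by 1,2-addition to the aldehyde and fluoride desilylation.

Step 20
Reactants: 36 (2S,3R)-1-[3,4-bis(benzyloxy)-5-bromo-2-fluorophenyl]-3-[3,4-bis(benzyloxy)phenyl]-2-(methoxymethoxy)propane-1,3-diol
Product: 37 (2R,3R)-7,8-bis(benzyloxy)-2-[3,4-bis(benzyloxy)phenyl]-6-bromo-3-(methoxymethoxy)chroman-4-ol
Conditions: KN(SiMe3)2 (1.3 equiv), 18-crown-6, THF, 0 → 50 °C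
Reagents that add atoms: none
Why: Intramolecular SNAr as in step 17, here helped by the bromine para to fluorine; C-2 is retained, so the flavan is again 2,3-cis (2R,3R).

Step 21
Reactants: 37 (2R,3R)-7,8-bis(benzyloxy)-2-[3,4-bis(benzyloxy)phenyl]-6-bromo-3-(methoxymethoxy)chroman-4-ol
Product: 38 (2R,3R,4S)-7,8-bis(benzyloxy)-2-[3,4-bis(benzyloxy)phenyl]-6-bromo-4-methoxychroman-3-ol
Conditions: HCl (1.25 M in MeOH)–CH2Cl2 1:1, 40 °C
Reagents that add atoms: methanol, CO
Why: SN1 methanolysis at C-4 with MOM cleavage; the C-6 bromine rules out self-condensation, and solvent capture is β (the same course as melacacidin → O-ethylisomelacacidin), although this centre is ionised again in step 22.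

**Union and end game**

Step 22
Reactants: 38 (2R,3R,4S)-7,8-bis(benzyloxy)-2-[3,4-bis(benzyloxy)phenyl]-6-bromo-4-methoxychroman-3-ol; 33 (2R,3S,4S)-7,8-bis(benzyloxy)-2-[3,4-bis(benzyloxy)phenyl]-4-[(2,6-dimethylphenyl)sulfanyl]chroman-3-ol
Product: 39 octa-O-benzyl-6-bromoepimesquitol-(4β→6)-4β-[(2,6-dimethylphenyl)sulfanyl]epimesquitol
Conditions: 38 (1.0 equiv), 33 (1.2 equiv), BF3·OEt2 (1.2 equiv), 4 Å sieves, CH2Cl2, −78 → −30 °C; aq NaHCO3
Reagents that add atoms: none
Why: Friedel–Crafts flavanyl-cation coupling with orthogonal leaving groups; the hard Lewis acid ionises only the C4–OMe bond, the hindered arylthio group is neither ionised nor transferred, C-6 of 33 (para to O1, ortho to 7-OBn) is its most nucleophilic carbon, and attack anti to the axial 3-OH sets upper C-4 as 4β (4S); reversible O-alkylation drains into the C–C product.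

Step 23
Reactants: 39 octa-O-benzyl-6-bromoepimesquitol-(4β→6)-4β-[(2,6-dimethylphenyl)sulfanyl]epimesquitol
Product: 40 octa-O-benzyl-6-bromoepimesquitol-(4β→6)-epimesquitol-4β-ol
Conditions: AgBF4 (2 equiv), 2,6-di-tert-butyl-4-methylpyridine (2.5 equiv), THF–H2O 10:1, 0 °C, dark
Reagents that add atoms: water, O
Why: Thiophilic silver-assisted SN1 hydrolysis; water captures the lower C-4 cation from the β face anti to the axial 3-OH and sets the 3,4-trans (4S) alcohol, and the hindered pyridine removes HBF4 so the product is not ionised again.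

Step 24
Reactants: 40 octa-O-benzyl-6-bromoepimesquitol-(4β→6)-epimesquitol-4β-ol
Product: 41 epimesquitol-(4β→6)-epimesquitol-4β-ol (target)
Conditions: H2 (1 atm), 10% Pd/C, Et3N (3 equiv), THF–MeOH 1:1, rt, 2–4 h; filter under Ar; Sephadex LH-20
Reagents that add atoms: none
Why: Catalytic hydrogenolysis; phenolic benzyl ethers and the aryl bromide cleave quickly on amine-moderated Pd/C, which does not hydrogenolyse secondary benzylic alcohols, the C2–O1 bonds or the interflavanyl bond, and Et3N traps HBr so no stereocentre is disturbed.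

## Compound list
1 | catechol (benzene-1,2-diol) | Oc1ccccc1O | starting material
2 | 1,2-bis(benzyloxy)benzene | c1ccc(COc2ccccc2OCc2ccccc2)cc1 | intermediate
3 | 1,2-bis(benzyloxy)-4-bromobenzene | Brc1ccc(OCc2ccccc2)c(OCc2ccccc2)c1 | intermediate
4 | 3,4-bis(benzyloxy)phenyllithium | [Li]c1ccc(OCc2ccccc2)c(OCc2ccccc2)c1 | intermediate (not isolated)
5 | 3,4-bis(benzyloxy)benzaldehyde | O=Cc1ccc(OCc2ccccc2)c(OCc2ccccc2)c1 | intermediate
6 | allyl alcohol (prop-2-en-1-ol) | C=CCO | starting material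
7 | 3-(methoxymethoxy)prop-1-ene (allyl MOM ether) | C=CCOCOC | intermediate
8 | (Z)-3-(methoxymethoxy)allyllithium | [Li]C/C=C\OCOC | intermediate (not isolated)
9 | [(Z)-3-(methoxymethoxy)allyl]bis(isopinocampheyl)borane, Ipc from (+)-α-pinene | COCO/C=C\CB([C@@H]1C[C@@H]2C[C@H]([C@H]1C)C2(C)C)[C@@H]1C[C@@H]2C[C@H]([C@H]1C)C2(C)C | intermediate (not isolated)
10 | bis(isopinocampheyl)borinate ester of 11 | B([C@@H]1C[C@@H]2C[C@H]([C@H]1C)C2(C)C)([C@@H]1C[C@@H]2C[C@H]([C@H]1C)C2(C)C)O[C@H](c1ccc(OCc2ccccc2)c(OCc2ccccc2)c1)[C@H](OCOC)C=C | intermediate (not isolated)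
11 | (1R,2R)-1-[3,4-bis(benzyloxy)phenyl]-2-(methoxymethoxy)but-3-en-1-ol | O[C@H](c1ccc(OCc2ccccc2)c(OCc2ccccc2)c1)[C@H](OCOC)C=C | intermediate
12 | (1R,2R)-1-[3,4-bis(benzyloxy)phenyl]-1-(tert-butyldimethylsilyloxy)-2-(methoxymethoxy)but-3-ene | CC(C)(C)[Si](C)(C)O[C@H](c1ccc(OCc2ccccc2)c(OCc2ccccc2)c1)[C@H](OCOC)C=C | intermediate
13 | (3R,4R)-4-[3,4-bis(benzyloxy)phenyl]-4-(tert-butyldimethylsilyloxy)-3-(methoxymethoxy)butane-1,2-diol, C-2 epimers | CC(C)(C)[Si](C)(C)O[C@H](c1ccc(OCc2ccccc2)c(OCc2ccccc2)c1)[C@H](OCOC)C(O)CO | intermediate (not isolated)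
14 | (2S,3R)-3-[3,4-bis(benzyloxy)phenyl]-3-(tert-butyldimethylsilyloxy)-2-(methoxymethoxy)propanal | CC(C)(C)[Si](C)(C)O[C@H](c1ccc(OCc2ccccc2)c(OCc2ccccc2)c1)[C@H](OCOC)C=O | intermediate
15 | 2-fluorophenol | Oc1ccccc1F | starting material
16 | 3-fluoro-2-hydroxybenzaldehyde | O=Cc1cccc(F)c1O | intermediate
17 | 3-fluoro-2-hydroxyphenyl formate | O=COc1cccc(F)c1O | intermediate (not isolated)
18 | 3-fluorobenzene-1,2-diol | Oc1cccc(F)c1O | intermediate
19 | 1,2-bis(benzyloxy)-3-fluorobenzene | Fc1cccc(OCc2ccccc2)c1OCc1ccccc1 | intermediate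
20 | 1,2-bis(benzyloxy)-4-bromo-3-fluorobenzene | Fc1c(Br)ccc(OCc2ccccc2)c1OCc1ccccc1 | intermediate
21 | 1-bromo-4-fluorobenzene | Fc1ccc(Br)cc1 | starting material
22 | 5-bromo-2-fluorophenyllithium | [Li]c1cc(Br)ccc1F | intermediate (not isolated)
23 | dimethyl 5-bromo-2-fluorophenylboronate | COB(OC)c1cc(Br)ccc1F | intermediate (not isolated)
24 | 5-bromo-2-fluorophenol | Oc1cc(Br)ccc1F | intermediate
25 | 6-bromo-3-fluoro-2-hydroxybenzaldehyde | O=Cc1c(Br)ccc(F)c1O | intermediate
26 | 6-bromo-3-fluoro-2-hydroxyphenyl formate | O=COc1c(Br)ccc(F)c1O | intermediate (not isolated)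
27 | 3-bromo-6-fluorobenzene-1,2-diol | Oc1c(Br)ccc(F)c1O | intermediate
28 | 2,3-bis(benzyloxy)-1-bromo-4-fluorobenzene | Fc1ccc(Br)c(OCc2ccccc2)c1OCc1ccccc1 | intermediate
29 | 3,4-bis(benzyloxy)-2-fluorophenyllithium | [Li]c1ccc(OCc2ccccc2)c(OCc2ccccc2)c1F | intermediate (not isolated)
30 | (2R,3R)-1-[3,4-bis(benzyloxy)-2-fluorophenyl]-3-[3,4-bis(benzyloxy)phenyl]-3-(tert-butyldimethylsilyloxy)-2-(methoxymethoxy)propan-1-ol, C-1 epimers | CC(C)(C)[Si](C)(C)O[C@H](c1ccc(OCc2ccccc2)c(OCc2ccccc2)c1)[C@H](OCOC)C(O)c1ccc(OCc2ccccc2)c(OCc2ccccc2)c1F | intermediate (not isolated)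
31 | (2S,3R)-1-[3,4-bis(benzyloxy)-2-fluorophenyl]-3-[3,4-bis(benzyloxy)phenyl]-2-(methoxymethoxy)propane-1,3-diol, C-1 epimers | O[C@H](c1ccc(OCc2ccccc2)c(OCc2ccccc2)c1)[C@H](OCOC)C(O)c1ccc(OCc2ccccc2)c(OCc2ccccc2)c1F | intermediate
32 | (2R,3R)-7,8-bis(benzyloxy)-2-[3,4-bis(benzyloxy)phenyl]-3-(methoxymethoxy)chroman-4-ol, 2,3-cis, C-4 epimers | c1cc2c(c(OCc3ccccc3)c1OCc1ccccc1)O[C@H](c1ccc(OCc3ccccc3)c(OCc3ccccc3)c1)[C@H](OCOC)C2O | intermediate
33 | (2R,3S,4S)-7,8-bis(benzyloxy)-2-[3,4-bis(benzyloxy)phenyl]-4-[(2,6-dimethylphenyl)sulfanyl]chroman-3-ol, 2,3-cis-3,4-trans (4β-S) | c1cc2c(c(OCc3ccccc3)c1OCc1ccccc1)O[C@H](c1ccc(OCc3ccccc3)c(OCc3ccccc3)c1)[C@H](O)[C@H]2Sc1c(C)cccc1C | intermediate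
34 | 3,4-bis(benzyloxy)-5-bromo-2-fluorophenyllithium | [Li]c1cc(Br)c(OCc2ccccc2)c(OCc2ccccc2)c1F | intermediate (not isolated)
35 | (2R,3R)-1-[3,4-bis(benzyloxy)-5-bromo-2-fluorophenyl]-3-[3,4-bis(benzyloxy)phenyl]-3-(tert-butyldimethylsilyloxy)-2-(methoxymethoxy)propan-1-ol, C-1 epimers | CC(C)(C)[Si](C)(C)O[C@H](c1ccc(OCc2ccccc2)c(OCc2ccccc2)c1)[C@H](OCOC)C(O)c1cc(Br)c(OCc2ccccc2)c(OCc2ccccc2)c1F | intermediate (not isolated)
36 | (2S,3R)-1-[3,4-bis(benzyloxy)-5-bromo-2-fluorophenyl]-3-[3,4-bis(benzyloxy)phenyl]-2-(methoxymethoxy)propane-1,3-diol, C-1 epimers | O[C@H](c1ccc(OCc2ccccc2)c(OCc2ccccc2)c1)[C@H](OCOC)C(O)c1cc(Br)c(OCc2ccccc2)c(OCc2ccccc2)c1F | intermediate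
37 | (2R,3R)-7,8-bis(benzyloxy)-2-[3,4-bis(benzyloxy)phenyl]-6-bromo-3-(methoxymethoxy)chroman-4-ol, 2,3-cis, C-4 epimers | Brc1cc2c(c(OCc3ccccc3)c1OCc1ccccc1)O[C@H](c1ccc(OCc3ccccc3)c(OCc3ccccc3)c1)[C@H](OCOC)C2O | intermediate
38 | (2R,3R,4S)-7,8-bis(benzyloxy)-2-[3,4-bis(benzyloxy)phenyl]-6-bromo-4-methoxychroman-3-ol (4β-OMe) | Brc1cc2c(c(OCc3ccccc3)c1OCc1ccccc1)O[C@H](c1ccc(OCc3ccccc3)c(OCc3ccccc3)c1)[C@H](O)[C@H]2OC | intermediate
39 | octa-O-benzyl-6-bromoepimesquitol-(4β→6)-4β-[(2,6-dimethylphenyl)sulfanyl]epimesquitol; upper unit 2R,3R,4S, lower unit 2R,3S,4S | Brc1cc2c(c(OCc3ccccc3)c1OCc1ccccc1)O[C@H](c1ccc(OCc3ccccc3)c(OCc3ccccc3)c1)[C@H](O)[C@H]2c1cc2c(c(OCc3ccccc3)c1OCc1ccccc1)O[C@H](c1ccc(OCc3ccccc3)c(OCc3ccccc3)c1)[C@H](O)[C@H]2Sc1c(C)cccc1C | intermediate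
40 | octa-O-benzyl-6-bromoepimesquitol-(4β→6)-epimesquitol-4β-ol; both units 2R,3R,4S | Brc1cc2c(c(OCc3ccccc3)c1OCc1ccccc1)O[C@H](c1ccc(OCc3ccccc3)c(OCc3ccccc3)c1)[C@H](O)[C@H]2c1cc2c(c(OCc3ccccc3)c1OCc1ccccc1)O[C@H](c1ccc(OCc3ccccc3)c(OCc3ccccc3)c1)[C@H](O)[C@H]2O | intermediate
41 | epimesquitol-(4β→6)-epimesquitol-4β-ol (CNP0143773.2); both units 2R,3R,4S | Oc1ccc([C@H]2Oc3c(ccc(O)c3O)[C@H](c3cc4c(c(O)c3O)O[C@H](c3ccc(O)c(O)c3)[C@H](O)[C@H]4O)[C@H]2O)cc1O | target

## Counts
Total step count: 24.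
Longest linear sequence: 12 steps (1, 2, 3, 5, 6, 7, 16, 17, 18, 22, 23, 24). The branch through steps 19, 20 and 21 is equally long.

## The three steps most likely to fail

**Step 17 (ring closure on a fluoride that has no electron-withdrawing group).** The C–F carbon carries a donating ortho benzyloxy group, so the SNAr may need forcing conditions. Step 20 is easier because of the para bromine. The fallback sets out from 30, which is isolated by leaving Bu4NF out of step 16.
- Dess–Martin periodinane oxidises the free carbinol of 30 to the 2-fluoroaryl ketone F1.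
- Bu4NF in THF at 0 °C then frees the benzylic alkoxide. It displaces the fluoride, now activated by the ortho carbonyl, to give the 2,3-cis-3-O-MOM-flavan-4-one F2.
- F2 is kept cold and reduced at once with NaBH4 in THF–MeOH at −40 °C, before C-3 can epimerise.
- The fallback comes back to the route at 32. The C-4 epimer ratio is again irrelevant.

**Step 22 (interflavanyl coupling).** A 7,8-dioxygenated ring A is a weaker nucleophile than a phloroglucinol ring. Slow C-alkylation, ether formation or thio-group transfer could therefore intervene. The fallback swaps the roles of the leaving groups. It sets out from 38 and 33.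
- 38 is thiolysed under the conditions of step 18 to the 6-bromo-4β-arylthioflavan-3-ol F3.
- 33 is hydrolysed with AgBF4/H2O as in step 23 to tetra-O-benzylisomelacacidin F4.
- The two hydroxyls of F4 are capped with Et3SiCl/imidazole to give the bis(triethylsilyl) ether F5.
- AgBF4 and 2,6-di-tert-butyl-4-methylpyridine in THF at 0 °C ionise only the C–S bond of F3. This is neutral thiophilic activation, the way C-4 thioethers have been joined to flavan-3,4-diols of this 7,8-dioxygenated series.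
- F5 captures the cation at C-6 to give the bis-silylated dimer F6.
- Bu4NF/AcOH removes the silyl groups. The fallback comes back at 40, so step 23 is not needed.

**Step 24 (debenzylation beside a benzylic C-4 hydroxyl).** Over-reduction would remove the lower 4-OH. The fallback sets out from 40.
- The three aliphatic hydroxyls are silylated with t-BuMe2SiOTf/2,6-lutidine to give the tris(tert-butyldimethylsilyl) ether F7.
- Hydrogenolysis (H2, 10% Pd/C, Et3N, EtOAc–THF) cannot reach the shielded C-4 oxygen and gives the octaphenol tris(silyl) ether F8.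
- Et3N·3HF in MeCN–THF at rt releases the hydroxyls. The fallback comes back at 41.

## Further compounds
F1 | step 17 | 2-fluoroaryl ketone: 1-[3,4-bis(benzyloxy)-2-fluorophenyl]-3-[3,4-bis(benzyloxy)phenyl]-3-(tert-butyldimethylsilyloxy)-2-(methoxymethoxy)propan-1-one | CC(C)(C)[Si](C)(C)O[C@H](c1ccc(OCc2ccccc2)c(OCc2ccccc2)c1)[C@H](OCOC)C(=O)c1ccc(OCc2ccccc2)c(OCc2ccccc2)c1F
F2 | step 17 | 2,3-cis-3-O-MOM-flavan-4-one: 7,8-bis(benzyloxy)-2-[3,4-bis(benzyloxy)phenyl]-3-(methoxymethoxy)chroman-4-one | c1cc2c(c(OCc3ccccc3)c1OCc1ccccc1)O[C@H](c1ccc(OCc3ccccc3)c(OCc3ccccc3)c1)[C@H](OCOC)C2=O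
F3 | step 22 | 6-bromo-4β-arylthioflavan-3-ol: 7,8-bis(benzyloxy)-2-[3,4-bis(benzyloxy)phenyl]-6-bromo-4-[(2,6-dimethylphenyl)sulfanyl]chroman-3-ol | Brc1cc2c(c(OCc3ccccc3)c1OCc1ccccc1)O[C@H](c1ccc(OCc3ccccc3)c(OCc3ccccc3)c1)[C@H](O)[C@H]2Sc1c(C)cccc1C
F4 | step 22 | tetra-O-benzylisomelacacidin: (2R,3R,4S)-7,8-bis(benzyloxy)-2-[3,4-bis(benzyloxy)phenyl]chroman-3,4-diol | c1cc2c(c(OCc3ccccc3)c1OCc1ccccc1)O[C@H](c1ccc(OCc3ccccc3)c(OCc3ccccc3)c1)[C@H](O)[C@H]2O
F5 | step 22 | bis(triethylsilyl) ether of F4 | c1cc2c(c(OCc3ccccc3)c1OCc1ccccc1)O[C@H](c1ccc(OCc3ccccc3)c(OCc3ccccc3)c1)[C@H](O[Si](CC)(CC)CC)[C@H]2O[Si](CC)(CC)CC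
F6 | step 22 | bis-silylated dimer: 3,4-bis(O-triethylsilyl) ether (lower unit) of 40 | Brc1cc2c(c(OCc3ccccc3)c1OCc1ccccc1)O[C@H](c1ccc(OCc3ccccc3)c(OCc3ccccc3)c1)[C@H](O)[C@H]2c1cc2c(c(OCc3ccccc3)c1OCc1ccccc1)O[C@H](c1ccc(OCc3ccccc3)c(OCc3ccccc3)c1)[C@H](O[Si](CC)(CC)CC)[C@H]2O[Si](CC)(CC)CC
F7 | step 24 | tris(tert-butyldimethylsilyl) ether of 40 | Brc1cc2c(c(OCc3ccccc3)c1OCc1ccccc1)O[C@H](c1ccc(OCc3ccccc3)c(OCc3ccccc3)c1)[C@H](O[Si](C)(C)C(C)(C)C)[C@H]2c1cc2c(c(OCc3ccccc3)c1OCc1ccccc1)O[C@H](c1ccc(OCc3ccccc3)c(OCc3ccccc3)c1)[C@H](O[Si](C)(C)C(C)(C)C)[C@H]2O[Si](C)(C)C(C)(C)C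
F8 | step 24 | octaphenol tris(silyl) ether: 3,3'',4''-tris(O-tert-butyldimethylsilyl) ether of 41 | c1cc2c(c(O)c1O)O[C@H](c1ccc(O)c(O)c1)[C@H](O[Si](C)(C)C(C)(C)C)[C@H]2c1cc2c(c(O)c1O)O[C@H](c1ccc(O)c(O)c1)[C@H](O[Si](C)(C)C(C)(C)C)[C@H]2O[Si](C)(C)C(C)(C)C
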